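| flask | substrate | free catalyst | time |
|---|---|---|---|
| teal | 0.500 M | 0.00500 M |  |
| ochre | 0.300 M | 0.00500 M |  |
| blue | 1.00 M | 0.00500 M |  |
| amber | 0.500 M | 0.00100 M | 13 min |

| run | time / min | [target] / M |
|---|---|---|
| teal run | 0.52 | 0.008 |
| teal run | 0.89 | 0.012 |
| teal run | 1.5 | 0.004 |
| teal run | 2.6 | 0.059 |
| teal run | 4.4 | 0.096 |
| teal run | 7.6 | 0.275 |
| teal run | 13 | 0.474 |
| ochre run | 0.52 | 0.006 |
| ochre run | 0.89 | 0.004 |
| ochre run | 1.5 | 0.007 |
| ochre run | 2.6 | 0.019 |
| ochre run | 4.4 | 0.040 |
| ochre run | 7.6 | 0.103 |
| ochre run | 13 | 0.210 |
| blue run | 0.52 | 0.014 |
| blue run | 0.89 | 0.022 |
| blue run | 1.5 | 0.063 |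
| blue run | 2.6 | 0.151 |
| blue run | 4.4 | 0.499 |
| blue run | 7.6 | 0.943 |
| blue run | 13 | 1.005 |

(scatter of a reading: 0.007 M)

- how the opening rate goes with [substrate] round the charge of the teal run: the exponent of the rate at two percent of substrate gone to target (one fixed amount of target, the same in the runs compared)
- the ochre run starts with 0.200 M less of substrate than the teal run, and with no target. Compared where both hold the same amount of substrate, once fifteen percent of what the ochre run was charged with has turned into target, is the ochre run faster, slower or alike (within a tenth)?
- target in the amber run at 13 min, as a share of the substrate charged
- which of these the readings show (the substrate kills the catalyst / the product ties up the catalyst / the product speeds the reaction / nothing beyond the main steps / an uncatalysed path runs beside / the substrate ties up the catalyst)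

**What do the early times show?** In the teal run, c(target) reads 0.004 M at 1.5 min, below the scatter of 0.007 M. The average rate up to 2.6 min is 0.0227 M min⁻¹, but from 4.4 min to 7.6 min it is 0.0559 M min⁻¹, though substrate has fallen. So the product speeds the reaction: this is autocatalysis.

**And the order in substrate?** Compare times to nearly equal target. Ochre against teal gives an exponent of 1.07, and teal against blue gives 0.794, so I say about 1.

**Where both hold equal substrate, which run is faster?** There the teal run holds 0.200 M more target than the ochre run. The readings put both runs at that substrate level between 4.4 min and 7.6 min. Over that span the ochre run averages 0.0197 M min⁻¹ against 0.0559 M min⁻¹ in the teal run, so the ochre run is slower.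

**What clock does a growing target keep?** Take the odds, c(target)/c(substrate), and work in powers of ten. In the teal run they go from 0.238 to 1.22 between those two readings. That gives the tenfold time, the time in which the odds grow by a factor of ten, 4.50 min. The teal run reaches even odds at about 7.21 min.

**The weak spot: no run varied the catalyst. What do you assume for the amber run?** My wager is that the catalyst supplies the first target, while growth runs between substrate and target. The amber charge of catalyst is 5.00 times smaller. If the first target goes in proportion to that charge, this costs 0.699 of a power of ten, or 3.14 min. Even odds then fall at 10.4 min. The remaining time to 13 min buys 0.588 of a power of ten, so the odds are 3.88 and the share is about 79.5%.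

The forecast gave 1, slower, 10% and the product speeds the reaction, and parts from my reckoning on the amber run by “assuming both terms scale with catalyst”, which is the teal run with its clock scaled as if first order in everything but substrate.

The flask gives an order of 1.0 in substrate, the ochre run slower, 76.5% in the amber run at 13 min, and the answer that the product speeds the reaction.

    2 free catalyst ⇌ catalyst dimer, settled at all times (134.0 M⁻¹)
    free catalyst + substrate → target + free catalyst (7.140 M⁻¹ min⁻¹)
    substrate + target → 2 target (0.8280 M⁻¹ min⁻¹)

The amber run's 76.5% means odds of 3.26, so on the tenfold time even odds in the amber run lie about 2.31 min before 13 min. The step in which substrate and target give two target carries this: without it the amber run reaches 7.33% instead of 76.5%. The blue run, charged with twice the substrate of the teal run, goes from a quarter to half of its charge between 3.19 min and 4.43 min, a tenfold time of 2.60 min, and the teal tenfold time, taken inversely with the charge, gives 2.25 min.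

The data come from a simulation for substances that don't exist.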